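Start with the easy reading: in the teal run D drops fast to a few percent and then stays low beside a larger Z.

in all of them: Q 16 mM (held)
- teal: D 0.38 M; run made earlier
- flask: D 0.25 M; time 80 min

teal run (percent of the D charged)

| time / min | G / % | Z / % | D / % |
|---|---|---|---|
| 2.00 | 1.4 | 34.3 | 36.2 |
| 3.00 | 2.2 | 40.7 | 18.7 |
| 5.00 | 2.5 | 44.5 | 5.9 |
| 8.00 | 3.0 | 40.6 | 3.5 |
| 15.0 | 4.1 | 34.2 | 2.6 |
| 25.0 | 4.1 | 27.7 | 2.9 |

(standard deviation of a reading: 0.5 percentage points)

- percent here means D units held: one L counts as two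
- at the start none of X is dissolved
- candidate steps: Z <-> E; D + X <-> G; Q <-> X; D + X <-> Z; D + Z -> L

- share of G in G plus Z at 12 s
- share of G in G plus Z at 80 min
- which of G and Z there is more of at 80 min

The latest teal pair gives Z at 9.55 times D. I call this the stall ratio: cZ over cD once D + X <-> Z stands at its balance (a pre-equilibrium). It is a reading, and D carries a scatter of 0.5 percentage points. I expect it to carry over to the flask, where Q is held at the same 16 mM, so late in the flask you should find Z about that many times D.

The forecast gave 3.3% at 12 s, 25% at 80 min, and Z in the lead. It read “D stalls at about Z/12”, where my pair gives 9.55.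

The flask gives 3.00% and 31.6%, with Z ahead, 16.7% against 7.74% of G, so the late share lands above the forecast.

    Z ⇌ E (K = 0.210, k = 0.0942 s⁻¹)
    D + X ⇌ G (K = 14000 L mol⁻¹, k = 0.0253 L mol⁻¹ s⁻¹)
    Q ⇌ X, rate k3*(csat - [X]) (kL = 0.208 s⁻¹)
    D + X ⇌ Z (K = 563 L mol⁻¹, k = 0.983 L mol⁻¹ s⁻¹)
    D + Z → L (k = 0.0205 L mol⁻¹ s⁻¹)

In the flask at 80.0 min, Z is made at 0.174 of the rate at which it is used up, each step taken net, and it has come down from 27.1% at 40.0 min. The flask ends with Z at 9.64 times D, beside the stall ratio of 9.55, and the neighbour flask charged with 0.62 M of D ends with 8.00% of Z, at 9.72 times D.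

The numbers in the tables are simulated with made-up constants.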